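Each oxolane ring (O1, C2 aryl, C3, C4 carbinol, C5) is disconnected across O1–C2 and C4–C5 into formaldehyde and a three-carbon C2–C3–C4 unit: a formal (3+2) annulation that exploits the 1,3-relationship between benzylic C2, where a para-oxygenated aryl group stabilises positive charge, and C4, which can be an enolate carbon. The precursor is a cyclopropane-fused butyrolactone (7) in which the C2–C4 bond is the strained, polarised bond; the lactone is a temporary ring that activates, relays configuration from C3 and later supplies the C3 hydroxymethyl and the benzylic CH2 on C4. One epoxide (13) made this way serves both halves, which are joined by biaryl cross-coupling.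

Key step: step 6

Remark: the oxolane atoms are numbered O1, C2 (aryl), C3 (CH2OH), C4 (carbinol), C5 (CH2) throughout; TIPS = triisopropylsilyl, TIPSO = triisopropylsilyloxy; formaldehyde 8 is taken from commercial paraformaldehyde.

Step 1
Reactants: 1 vanillin
Product: 2 3-methoxy-4-(TIPSO)benzaldehyde
Conditions: TIPSCl, imidazole, DMF, rt
Reagents that add atoms: triisopropylsilyl chloride, CC(C)[Si](Cl)(C(C)C)C(C)C
Why: O-silylation of the phenol should give an ether that is stable to base and hydride and keeps the para oxygen an electron donor for the later cyclopropane opening; no stereocentre is formed.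

Step 2
Reactants: 2 3-methoxy-4-(TIPSO)benzaldehyde
Product: 3 methyl (Z)-3-[3-methoxy-4-(TIPSO)phenyl]prop-2-enoate
Conditions: (CF3CH2O)2P(O)CH2CO2Me, KHMDS, 18-crown-6, THF, −78 °C
Reagents that add atoms: methyl bis(2,2,2-trifluoroethyl)phosphonoacetate, COC(=O)CP(=O)(OCC(F)(F)F)OCC(F)(F)F
Why: Still–Gennari variant of the Horner–Wadsworth–Emmons olefination, in which fast elimination from the kinetic adduct of the electron-poor phosphonate should give the Z alkene that the endo-aryl cyclopropane requires.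

Step 3
Reactants: 3 methyl (Z)-3-[3-methoxy-4-(TIPSO)phenyl]prop-2-enoate
Product: 4 (Z)-3-[3-methoxy-4-(TIPSO)phenyl]prop-2-en-1-ol
Conditions: DIBAL-H (2.2 equiv), CH2Cl2, −78 °C; aqueous potassium sodium tartrate work-up
Reagents that add atoms: none
Why: 1,2-reduction of the enoate by the aluminium hydride should leave the Z double bond and the aryl silyl ether untouched.

Step 4
Reactants: 4 (Z)-3-[3-methoxy-4-(TIPSO)phenyl]prop-2-en-1-ol
Product: 6 (Z)-3-[3-methoxy-4-(TIPSO)phenyl]prop-2-en-1-yl diazoacetate, via allylic bromoacetate 5 (not isolated)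
Conditions: BrCH2COBr, NaHCO3, MeCN, 0 °C; then TsNHNHTs, DBU, THF, 0 °C
Reagents that add atoms: bromoacetyl bromide, BrCC(=O)Br; N,N'-ditosylhydrazine, Cc1ccc(cc1)S(=O)(=O)NNS(=O)(=O)c1ccc(C)cc1
Why: acylation, then N-alkylation of the bis-sulfonylhydrazine and twofold base-induced loss of sulfinate, is a standard diazoacetate synthesis that should not isomerise the Z allylic ester.

Step 5
Reactants: 6 (Z)-3-[3-methoxy-4-(TIPSO)phenyl]prop-2-en-1-yl diazoacetate
Product: 7 (1S,5R,6S)-6-[3-methoxy-4-(TIPSO)phenyl]-3-oxabicyclo[3.1.0]hexan-2-one (aryl endo)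
Conditions: Rh2(5R-MEPY)4 (1 mol %), CH2Cl2, reflux, slow addition
Reagents that add atoms: none
Why: intramolecular cyclopropanation by a chiral dirhodium carboxamidate carbenoid (divalent rhodium) is concerted, so the Z geometry should place the aryl group endo (cis to the lactone CH2O arm), and the catalyst antipode is chosen to give the 1S,5R,6S series (expected to be the 5R catalyst by analogy with other Z allylic diazoacetates); C5 set here carries the absolute configuration of the whole route.

Step 6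
Reactants: 7 (1S,5R,6S)-6-[3-methoxy-4-(TIPSO)phenyl]-3-oxabicyclo[3.1.0]hexan-2-one; 8 formaldehyde (as paraformaldehyde)
Product: 9 (1R,5R,6S)-6-[3-methoxy-4-(TIPSO)phenyl]-3,7-dioxabicyclo[3.3.0]octan-2-one (cis-fused, aryl exo)
Conditions: paraformaldehyde (5 equiv), Sc(OTf)3 (20 mol %), 4 Å MS, ClCH2CH2Cl, 40 °C
Reagents that add atoms: none
Why: Proposed new method: a Lewis-acid-catalysed (3+2) annulation of a donor–acceptor cyclopropane with an aldehyde, whose closest known type is the Sn(OTf)2- or Sc(OTf)3-catalysed annulation of 2-arylcyclopropane-1,1-diesters with aldehydes, is extended to a cyclopropane activated by one lactone carbonyl and to formaldehyde. Sc(OTf)3 on the lactone carbonyl polarises the C1–C6 bond, which the para-silyloxyaryl donor and the strain of the endo aryl group make labile; the formaldehyde oxygen attacks benzylic C6 with inversion and the oxocarbenium ion so formed is closed by the scandium lactone enolate at C1 (5-(enolexo)-endo-trig), so that the O–C6 and C1–CH2 bonds arise in one operation. C5 is not touched and relays its configuration; C1 can only close cis on the lactone ring; C6 becomes exo, trans to the CH2O arm, by inversion of the endo-aryl cyclopropane. If the opening turns ionic the same isomer is expected, because the aryl group prefers the convex face and the benzylic ether can equilibrate under the conditions. The selectivity needed is capture of the benzylic cation by formaldehyde in preference to proton loss or arylation, which excess paraformaldehyde and a low cation concentration under catalytic Sc(OTf)3 should secure.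

Step 7
Reactants: 9 (1R,5R,6S)-6-[3-methoxy-4-(TIPSO)phenyl]-3,7-dioxabicyclo[3.3.0]octan-2-one
Product: 10 (1S,5R,6S)-1-hydroxy-6-[3-methoxy-4-(TIPSO)phenyl]-3,7-dioxabicyclo[3.3.0]octan-2-one
Conditions: KHMDS, THF, −78 °C; then 2-(phenylsulfonyl)-3-phenyloxaziridine, −78 °C; AcOH quench
Reagents that add atoms: 2-(phenylsulfonyl)-3-phenyloxaziridine, O=S(=O)(N1OC1c1ccccc1)c1ccccc1
Why: electrophilic hydroxylation of the potassium lactone enolate by an N-sulfonyloxaziridine; the cis-fused bicycle can take up oxygen only on its convex face, so the new hydroxyl on C1 should be trans to the CH2O arm on C5, as in the target.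

Step 8
Reactants: 10 (1S,5R,6S)-1-hydroxy-6-[3-methoxy-4-(TIPSO)phenyl]-3,7-dioxabicyclo[3.3.0]octan-2-one
Product: 11 (3R,4R,5S)-3,4-bis(hydroxymethyl)-5-[3-methoxy-4-(TIPSO)phenyl]oxolan-3-ol
Conditions: LiBH4, THF, 0 °C → rt
Reagents that add atoms: none
Why: borohydride reduction of the α-hydroxy lactone should open the temporary ring to two primary alcohols without touching the stereocentres or the aryl silyl ether.

Step 9
Reactants: 11 (3R,4R,5S)-3,4-bis(hydroxymethyl)-5-[3-methoxy-4-(TIPSO)phenyl]oxolan-3-ol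
Product: 13 [(3R,6S,7R)-6-[3-methoxy-4-(TIPSO)phenyl]-1,5-dioxaspiro[2.4]heptan-7-yl]methanol, via primary tosylate 12 (not isolated)
Conditions: Bu2SnO (5 mol %), TsCl (1.05 equiv), Et3N, CH2Cl2, 0 °C → rt; then K2CO3, MeOH, 0 °C
Reagents that add atoms: none
Why: tin-catalysed sulfonylation passes through the five-membered stannylene acetal of the 1,2-diol and should therefore tosylate its primary hydroxyl in preference to the isolated one, after which the tertiary alkoxide closes the epoxide by 3-exo-tet displacement with the carbinol configuration retained.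

Step 10
Reactants: 13 [(3R,6S,7R)-6-[3-methoxy-4-(TIPSO)phenyl]-1,5-dioxaspiro[2.4]heptan-7-yl]methanol
Product: 14 4-[(3R,6S,7R)-7-(hydroxymethyl)-1,5-dioxaspiro[2.4]heptan-6-yl]-2-methoxyphenol
Conditions: TBAF (1.1 equiv), AcOH (1.1 equiv), THF, 0 °C
Reagents that add atoms: none
Why: fluoride-mediated cleavage of the aryl silyl ether, buffered with acetic acid so that the liberated phenoxide does not open the epoxide or the benzylic ether.

Step 11
Reactants: 15 4-bromo-2-methoxyphenol
Product: 16 (4-bromo-2-methoxyphenoxy)triisopropylsilane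
Conditions: TIPSCl, imidazole, DMF, rt
Reagents that add atoms: triisopropylsilyl chloride, CC(C)[Si](Cl)(C(C)C)C(C)C
Why: O-silylation of the phenol makes the aryl bromide fit for Grignard formation.

Step 12
Reactants: 16 (4-bromo-2-methoxyphenoxy)triisopropylsilane; 14 4-[(3R,6S,7R)-7-(hydroxymethyl)-1,5-dioxaspiro[2.4]heptan-6-yl]-2-methoxyphenol
Product: 18 (3S,4R,5S)-5-(4-hydroxy-3-methoxyphenyl)-4-(hydroxymethyl)-3-[3-methoxy-4-(TIPSO)benzyl]oxolan-3-ol, via arylmagnesium bromide 17 (not isolated)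
Conditions: Mg, LiCl, THF, rt (16, 4.5 equiv); then 14, CuI (20 mol %), THF, −30 → 0 °C
Reagents that add atoms: none
Why: copper-catalysed SN2 opening of the 2,2-disubstituted epoxide by the aryl Grignard reagent at its CH2 terminus should leave the configured tertiary carbinol untouched, the phenol and primary alcohol being carried as magnesium salts by excess reagent.

Step 13
Reactants: 18 (3S,4R,5S)-5-(4-hydroxy-3-methoxyphenyl)-4-(hydroxymethyl)-3-[3-methoxy-4-(TIPSO)benzyl]oxolan-3-ol
Product: 19 (3S,4R,5S)-5-(4-hydroxy-3-iodo-5-methoxyphenyl)-4-(hydroxymethyl)-3-[3-methoxy-4-(TIPSO)benzyl]oxolan-3-ol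
Conditions: NIS (1.05 equiv), DMF, 0 °C
Reagents that add atoms: N-iodosuccinimide, O=C1CCC(=O)N1I
Why: electrophilic aromatic iodination is directed by the free phenol to its only open ortho position (para is blocked), and the silylated guaiacyl ring is less activated.

Step 14
Reactants: 20 2-bromo-6-methoxyphenol
Product: 21 2-bromo-4-iodo-6-methoxyphenol
Conditions: NIS, p-TsOH (cat.), MeCN, rt
Reagents that add atoms: N-iodosuccinimide, O=C1CCC(=O)N1I
Why: electrophilic iodination of a 2,6-disubstituted phenol should go to the free para position.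

Step 15
Reactants: 21 2-bromo-4-iodo-6-methoxyphenol
Product: 22 (2-bromo-4-iodo-6-methoxyphenoxy)triisopropylsilane
Conditions: TIPSOTf, 2,6-lutidine, CH2Cl2, 0 °C → rt
Reagents that add atoms: triisopropylsilyl triflate, CC(C)[Si](OS(=O)(=O)C(F)(F)F)(C(C)C)C(C)C
Why: the silyl triflate is used because the phenol is flanked by two ortho substituents; O-silylation.

Step 16
Reactants: 22 (2-bromo-4-iodo-6-methoxyphenoxy)triisopropylsilane; 13 [(3R,6S,7R)-6-[3-methoxy-4-(TIPSO)phenyl]-1,5-dioxaspiro[2.4]heptan-7-yl]methanol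
Product: 24 (3S,4R,5S)-3-[3-bromo-5-methoxy-4-(TIPSO)benzyl]-4-(hydroxymethyl)-5-[3-methoxy-4-(TIPSO)phenyl]oxolan-3-ol, via arylmagnesium chloride 23 (not isolated)
Conditions: iPrMgCl·LiCl, THF, −20 °C (22, 3 equiv); then 13, CuI (20 mol %), −30 → 0 °C
Reagents that add atoms: none
Why: iodine–magnesium exchange is much faster than bromine–magnesium exchange, so the Grignard reagent should keep its bromide (meta to magnesium, no aryne), and copper-catalysed SN2 opening of the epoxide at CH2 gives the tertiary benzyl carbinol with the configuration unchanged.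

Step 17
Reactants: 24 (3S,4R,5S)-3-[3-bromo-5-methoxy-4-(TIPSO)benzyl]-4-(hydroxymethyl)-5-[3-methoxy-4-(TIPSO)phenyl]oxolan-3-ol; 19 (3S,4R,5S)-5-(4-hydroxy-3-iodo-5-methoxyphenyl)-4-(hydroxymethyl)-3-[3-methoxy-4-(TIPSO)benzyl]oxolan-3-ol
Product: 26 tris-TIPS ether of the target (free phenol on the aryl ring at C2 of half A; TIPS on the other three phenols), via pinacol boronate 25 (not isolated)
Conditions: B2pin2, Pd(dppf)Cl2 (5 mol %), KOAc, 1,4-dioxane, 90 °C; then 19, aq. K3PO4, 80 °C
Reagents that add atoms: none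
Why: Miyaura borylation of the aryl bromide followed in the same flask by Suzuki–Miyaura coupling with the aryl iodide (fast oxidative addition to zerovalent palladium) should form the biaryl bond with one ortho substituent on each ring and tolerate the free hydroxyl groups; no stereocentre is involved.

Step 18
Reactants: 26 tris-TIPS ether of the target
Product: 27 CNP0269573.1
Conditions: TBAF (4 equiv), AcOH (4 equiv), THF, 0 °C → rt
Reagents that add atoms: none
Why: buffered fluoride cleaves the three aryl silyl ethers in one operation under conditions that should not ionise the para-hydroxybenzylic ethers, so no hydrogenolysis is needed anywhere in the route.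

Compound list
1 | vanillin | COc1cc(C=O)ccc1O | starting material
2 | 3-methoxy-4-(TIPSO)benzaldehyde | COc1cc(C=O)ccc1O[Si](C(C)C)(C(C)C)C(C)C | intermediate
3 | methyl (Z)-3-[3-methoxy-4-(TIPSO)phenyl]prop-2-enoate | COC(=O)/C=C\c1ccc(O[Si](C(C)C)(C(C)C)C(C)C)c(OC)c1 | intermediate
4 | (Z)-3-[3-methoxy-4-(TIPSO)phenyl]prop-2-en-1-ol | OC/C=C\c1ccc(O[Si](C(C)C)(C(C)C)C(C)C)c(OC)c1 | intermediate
5 | (Z)-3-[3-methoxy-4-(TIPSO)phenyl]prop-2-en-1-yl bromoacetate | BrCC(=O)OC/C=C\c1ccc(O[Si](C(C)C)(C(C)C)C(C)C)c(OC)c1 | intermediate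
6 | (Z)-3-[3-methoxy-4-(TIPSO)phenyl]prop-2-en-1-yl diazoacetate | [N-]=[N+]=CC(=O)OC/C=C\c1ccc(O[Si](C(C)C)(C(C)C)C(C)C)c(OC)c1 | intermediate
7 | (1S,5R,6S)-6-[3-methoxy-4-(TIPSO)phenyl]-3-oxabicyclo[3.1.0]hexan-2-one | O=C1OC[C@@H]2[C@H](c3ccc(O[Si](C(C)C)(C(C)C)C(C)C)c(OC)c3)[C@H]12 | intermediate
8 | formaldehyde (as paraformaldehyde) | C=O | starting material
9 | (1R,5R,6S)-6-[3-methoxy-4-(TIPSO)phenyl]-3,7-dioxabicyclo[3.3.0]octan-2-one | O=C1OC[C@@H]2[C@@H](c3ccc(O[Si](C(C)C)(C(C)C)C(C)C)c(OC)c3)OC[C@H]12 | intermediate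
10 | (1S,5R,6S)-1-hydroxy-6-[3-methoxy-4-(TIPSO)phenyl]-3,7-dioxabicyclo[3.3.0]octan-2-one | O=C1OC[C@@H]2[C@@H](c3ccc(O[Si](C(C)C)(C(C)C)C(C)C)c(OC)c3)OC[C@]12O | intermediate
11 | (3R,4R,5S)-3,4-bis(hydroxymethyl)-5-[3-methoxy-4-(TIPSO)phenyl]oxolan-3-ol | OC[C@@]1(O)CO[C@H](c2ccc(O[Si](C(C)C)(C(C)C)C(C)C)c(OC)c2)[C@H]1CO | intermediate
12 | [(3S,4R,5S)-3-hydroxy-4-(hydroxymethyl)-5-[3-methoxy-4-(TIPSO)phenyl]oxolan-3-yl]methyl 4-methylbenzenesulfonate | Cc1ccc(cc1)S(=O)(=O)OC[C@@]1(O)CO[C@H](c2ccc(O[Si](C(C)C)(C(C)C)C(C)C)c(OC)c2)[C@H]1CO | intermediate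
13 | [(3R,6S,7R)-6-[3-methoxy-4-(TIPSO)phenyl]-1,5-dioxaspiro[2.4]heptan-7-yl]methanol | OC[C@@H]1[C@@H](c2ccc(O[Si](C(C)C)(C(C)C)C(C)C)c(OC)c2)OC[C@]12CO2 | intermediate
14 | 4-[(3R,6S,7R)-7-(hydroxymethyl)-1,5-dioxaspiro[2.4]heptan-6-yl]-2-methoxyphenol | OC[C@@H]1[C@@H](c2ccc(O)c(OC)c2)OC[C@]12CO2 | intermediate
15 | 4-bromo-2-methoxyphenol | COc1cc(Br)ccc1O | starting material
16 | (4-bromo-2-methoxyphenoxy)triisopropylsilane | COc1cc(Br)ccc1O[Si](C(C)C)(C(C)C)C(C)C | intermediate
17 | [3-methoxy-4-(TIPSO)phenyl]magnesium bromide | COc1cc([Mg]Br)ccc1O[Si](C(C)C)(C(C)C)C(C)C | intermediate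
18 | (3S,4R,5S)-5-(4-hydroxy-3-methoxyphenyl)-4-(hydroxymethyl)-3-[3-methoxy-4-(TIPSO)benzyl]oxolan-3-ol | COc1cc(C[C@@]2(O)CO[C@H](c3ccc(O)c(OC)c3)[C@H]2CO)ccc1O[Si](C(C)C)(C(C)C)C(C)C | intermediate
19 | (3S,4R,5S)-5-(4-hydroxy-3-iodo-5-methoxyphenyl)-4-(hydroxymethyl)-3-[3-methoxy-4-(TIPSO)benzyl]oxolan-3-ol | COc1cc(C[C@@]2(O)CO[C@H](c3cc(I)c(O)c(OC)c3)[C@H]2CO)ccc1O[Si](C(C)C)(C(C)C)C(C)C | intermediate
20 | 2-bromo-6-methoxyphenol | COc1cccc(Br)c1O | starting material
21 | 2-bromo-4-iodo-6-methoxyphenol | COc1cc(I)cc(Br)c1O | intermediate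
22 | (2-bromo-4-iodo-6-methoxyphenoxy)triisopropylsilane | COc1cc(I)cc(Br)c1O[Si](C(C)C)(C(C)C)C(C)C | intermediate
23 | [3-bromo-5-methoxy-4-(TIPSO)phenyl]magnesium chloride (LiCl complex) | COc1cc([Mg]Cl)cc(Br)c1O[Si](C(C)C)(C(C)C)C(C)C | intermediate
24 | (3S,4R,5S)-3-[3-bromo-5-methoxy-4-(TIPSO)benzyl]-4-(hydroxymethyl)-5-[3-methoxy-4-(TIPSO)phenyl]oxolan-3-ol | COc1cc(C[C@@]2(O)CO[C@H](c3ccc(O[Si](C(C)C)(C(C)C)C(C)C)c(OC)c3)[C@H]2CO)cc(Br)c1O[Si](C(C)C)(C(C)C)C(C)C | intermediate
25 | pinacol boronate of 24 (Bpin in place of Br) | COc1cc(C[C@@]2(O)CO[C@H](c3ccc(O[Si](C(C)C)(C(C)C)C(C)C)c(OC)c3)[C@H]2CO)cc(B3OC(C)(C)C(C)(C)O3)c1O[Si](C(C)C)(C(C)C)C(C)C | intermediate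
26 | tris-TIPS ether of the target | COc1cc(C[C@@]2(O)CO[C@H](c3cc(OC)c(O)c(-c4cc(C[C@@]5(O)CO[C@H](c6ccc(O[Si](C(C)C)(C(C)C)C(C)C)c(OC)c6)[C@H]5CO)cc(OC)c4O[Si](C(C)C)(C(C)C)C(C)C)c3)[C@H]2CO)ccc1O[Si](C(C)C)(C(C)C)C(C)C | intermediate
27 | CNP0269573.1 | COc1cc(C[C@@]2(O)CO[C@H](c3cc(OC)c(O)c(-c4cc(C[C@@]5(O)CO[C@H](c6ccc(O)c(OC)c6)[C@H]5CO)cc(OC)c4O)c3)[C@H]2CO)ccc1O | target

Total step count: 18. Longest linear sequence: 14 steps (steps 1–10, 12, 13, 17, 18).

Steps most likely to fail

Step 6. The single lactone carbonyl may polarise the cyclopropane too weakly, so that ring opening is slow and the benzylic cation, once formed, is lost to proton loss or oligomerisation before formaldehyde is captured. The fallback adds a second acceptor so that the annulation becomes the established diester case. It sets out from allylic alcohol 4: acylation with methyl malonyl chloride and pyridine should give methyl (Z)-3-[3-methoxy-4-(TIPSO)phenyl]prop-2-en-1-yl malonate F1, and diazo transfer (p-acetamidobenzenesulfonyl azide, Et3N, MeCN) the diazomalonate F2. Intramolecular cyclopropanation (CuOTf with a chiral bis(oxazoline) ligand, stereospecific for the Z alkene) should give methyl (1S,5R,6R)-6-[3-methoxy-4-(TIPSO)phenyl]-2-oxo-3-oxabicyclo[3.1.0]hexane-1-carboxylate F3; lower enantioselectivity is expected here, so enrichment by crystallisation is planned. The doubly activated cyclopropane should undergo the known Sn(OTf)2-catalysed annulation with paraformaldehyde to give methyl (1R,5R,6S)-6-[3-methoxy-4-(TIPSO)phenyl]-2-oxo-3,7-dioxabicyclo[3.3.0]octane-1-carboxylate F4. Krapcho demethoxycarbonylation (LiCl, wet DMSO, 130 °C), with the cis ring fusion enforced on protonation, comes back to the route at lactone 9.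

Step 9. Sulfonylation may occur at the wrong primary hydroxyl, after which base would close an oxetane or a second oxolane ring instead of the epoxide. The fallback differentiates the hydroxyls by protection instead of by catalyst control. It sets out from triol 11: 2,2-dimethoxypropane with PPTS should give the five-membered acetonide of the 1,2-diol F5, benzoyl chloride and pyridine the benzoate of the remaining primary alcohol F6, and aqueous acetic acid the diol benzoate F7. TsCl in pyridine can then sulfonylate only the single free primary hydroxyl to give tosylate F8. K2CO3 in methanol closes the epoxide and cleaves the benzoate in the same operation, coming back to the route at epoxide 13.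

Step 17. The boronate flanked by the bulky silyl ether may transmetalate slowly and suffer protodeboronation or base-induced desilylation under the aqueous basic conditions. The fallback replaces the boron partner by a tin partner under base-free conditions. It sets out from bromide 24: hexamethylditin with Pd(PPh3)4 in toluene at 100 °C should give the trimethylstannane F9, and Stille coupling of F9 with iodide 19 (Pd(PPh3)4, CuI, CsF, DMF, 45 °C) comes back to the route at 26.

Further compounds
F1 | step 6 | methyl (Z)-3-[3-methoxy-4-(TIPSO)phenyl]prop-2-en-1-yl malonate | COC(=O)CC(=O)OC/C=C\c1ccc(O[Si](C(C)C)(C(C)C)C(C)C)c(OC)c1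
F2 | step 6 | methyl (Z)-3-[3-methoxy-4-(TIPSO)phenyl]prop-2-en-1-yl diazomalonate | COC(=O)C(=[N+]=[N-])C(=O)OC/C=C\c1ccc(O[Si](C(C)C)(C(C)C)C(C)C)c(OC)c1
F3 | step 6 | methyl (1S,5R,6R)-6-[3-methoxy-4-(TIPSO)phenyl]-2-oxo-3-oxabicyclo[3.1.0]hexane-1-carboxylate | O=C1OC[C@@H]2[C@H](c3ccc(O[Si](C(C)C)(C(C)C)C(C)C)c(OC)c3)[C@]12C(=O)OC
F4 | step 6 | methyl (1R,5R,6S)-6-[3-methoxy-4-(TIPSO)phenyl]-2-oxo-3,7-dioxabicyclo[3.3.0]octane-1-carboxylate | O=C1OC[C@@H]2[C@@H](c3ccc(O[Si](C(C)C)(C(C)C)C(C)C)c(OC)c3)OC[C@]12C(=O)OC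
F5 | step 9 | acetonide of the 1,2-diol of 11 (spiro-dioxolane at C4, free CH2OH on C3) | CC1(C)OC[C@@]2(O1)CO[C@H](c3ccc(O[Si](C(C)C)(C(C)C)C(C)C)c(OC)c3)[C@H]2CO
F6 | step 9 | benzoate of F5 | CC1(C)OC[C@@]2(O1)CO[C@H](c3ccc(O[Si](C(C)C)(C(C)C)C(C)C)c(OC)c3)[C@H]2COC(=O)c4ccccc4
F7 | step 9 | diol benzoate (benzoate on the C3 hydroxymethyl of 11) | OC[C@@]1(O)CO[C@H](c2ccc(O[Si](C(C)C)(C(C)C)C(C)C)c(OC)c2)[C@H]1COC(=O)c3ccccc3
F8 | step 9 | primary tosylate of F7 | Cc1ccc(cc1)S(=O)(=O)OC[C@@]2(O)CO[C@H](c3ccc(O[Si](C(C)C)(C(C)C)C(C)C)c(OC)c3)[C@H]2COC(=O)c4ccccc4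
F9 | step 17 | trimethylstannane from 24 (SnMe3 in place of Br) | COc1cc(C[C@@]2(O)CO[C@H](c3ccc(O[Si](C(C)C)(C(C)C)C(C)C)c(OC)c3)[C@H]2CO)cc([Sn](C)(C)C)c1O[Si](C(C)C)(C(C)C)C(C)C
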